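## The problem

The target is a 3,3,5,5-tetrasubstituted 1,2-dioxolane (O1–O2–C3–C4–C5). C3 carries a methyl group and the CH2CO2H arm. C5 carries a methyl group and a chain C6–C17 with a methyl-branched stereocentre at C7 (R), an isolated E alkene (C12=C13) and an E styrenyl alkene (C16=C17). The chain is linear and is best grown outwards from C7, and the ring is best closed through a C–O bond so that the O–O bond arrives intact from H2O2. C3 is S and C5 is R, with the two ring methyl groups trans. Both are fully substituted, 1,3-related across the C4 methylene and flanked by groups of similar size, so neither can be corrected by epimerisation nor relied on to control the other, and acyclic C7 is too remote to bias C5. Each of the three centres therefore needs its own source of chirality. The O–O bond will not survive low-valent metals, phosphines, hydrogenation or hydride at the ring, and once the arm is at the carbonyl level the peroxide sits β to a carbonyl and is open to base-induced elimination; the styrenyl diene does not tolerate strong acid or unselective oxidants. The enabling feature is the methyl group on C5: it is the footprint of a proton added to a methylidene (C5=CH2), and a hydroperoxide on C3 then has its terminal oxygen five atoms from C5, so protonation and C5–O1 bond formation can close the ring in one acid-catalysed event.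

## Retrosynthesis

**Arm oxidation level.** Target 31 is taken back to primary alcohol 29 and its acetate 28; no C–C bond is cut. This keeps the peroxide away from a β-carbonyl group during every basic step. The forward steps are a methanolysis and a near-neutral alcohol-to-acid oxidation (through aldehyde 30) that must spare two alkenes and the O–O bond.

**C12=C13.** Acetate 28 is cut into aldehyde 19 and phenyltetrazolyl sulfone 26 (Julia–Kocienski olefination). Cutting here, rather than at C16=C17 or at a chain C–C bond, removes the whole acid-sensitive styrenyl diene in one piece and postpones it until after the acid-mediated ring closure. A cross-metathesis at the same bond would save a step but gives E/Z mixtures. The forward reaction must be E-selective and must leave acetate and peroxide alone.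

**C12 aldehyde.** Aldehyde 19 comes from the chain-end alkene of 18 by ozonolysis. A monosubstituted alkene is the cheapest spectator for the ring closure: it needs no protecting-group steps, does not bind the acid, and is far less basic than a methylidene. A silyl ether at C12 would serve equally but costs two or three more steps.

**C5–O1 (key step).** Dioxolane 18 is opened at C5–O1 to hydroperoxy alkene 17. Against cutting O2–C3 or both C–O bonds, this cut leaves an acyclic precursor whose only stereocentres (C3, C7) can be made independently, and it turns the C5 methyl into a methylidene. The forward reaction must add O–H across the 1,1-disubstituted alkene in the Markovnikov sense, 5-exo, with catalyst control of the C5 face. The arm hydroxyl is acetylated so that the hydroperoxide is the only oxygen nucleophile.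

**C3–O2.** Acetate 17 comes from hydroperoxy alcohol 16, and 16 from oxetane 15 by cutting C3–O2. Opening a 2,2-disubstituted oxetane with H2O2 at the tertiary carbon is a known, invertive, strain-driven reaction, and it releases the two-carbon arm as the primary alcohol in the same event. The precursor has no peroxide. The forward step must proceed with inversion and without ionisation at C3.

**Oxetane and C4–C5.** Oxetane 15 is contracted by one carbon to epoxide 14 (sulfoxonium ylide ring expansion in the forward sense, C3–O untouched). Epoxide 14 is cut at C4–C5 into glycidyl sulfonate 11 (from 2-methylglycidol 10) and alkenylmagnesium reagent 12 (from bromodiene 9). Chiral-pool sources that already hold both two-carbon arms on C3 were weighed. They place the carboxyl group on the arm that must become the oxetane, so the oxidation levels of the two arms would have to be exchanged first, and C5 would then be built by acylation and methylenation next to a base-sensitive oxetane. The four-carbon epoxide reaches 15 in two steps from 9 and brings the methylidene in with the fragment.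

**Bromodiene 9.** Bromodiene 9 is cut at C8–C9 into tosylate 6 and Grignard reagent 8 (from bromide 7). Tosylate 6 goes back through alcohol 5 to imide 4, which is cut at C6–C7 into propanoyl oxazolidinone 1 and 2,3-dibromopropene 2. The auxiliary alkylation sets C7 and installs the alkenyl bromide in one step.

**Sulfone 26.** Sulfone 26 goes back through sulfide 25 and alcohol 24 to ester 23, which is cut at C14–C15 into tert-butyl acetate 20 and cinnamyl bromide 21. The E styrenyl geometry is bought, not made.

## Roads not taken

Alternative 1: Cut both C–O bonds of the ring. The full-chain enone (6R,11E,15E)-4,6-dimethyl-16-phenylhexadeca-3,11,15-trien-2-one A1 would take up H2O2 under a primary amine salt (9-amino-9-deoxy-epi-quinine trichloroacetate). Conjugate addition forms C5–O1 and hemiketalisation forms O2–C3, giving peroxyhemiketal A2.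
- Merits: the shortest of the four roads; stereoconvergent in the enone geometry; mild enough to carry the complete diene chain; no protecting group on the arm.
- Weak points: C5 is a fully substituted β-carbon, so both iminium formation and face selection between methyl and CH2R are far harder than for the β-monosubstituted enones on which this catalysis rests. C3 remains a hemiketal, so the acetic acid arm needs a later peroxycarbenium C–C bond formation under a strong Lewis acid, with only substrate control at C3 and with the styrenyl diene exposed.
- Comparison: the chosen plan is longer. It sets C3 by a stereospecific inversion from a purchased centre and never exposes the diene to acid.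

Alternative 2: Cut O2–C3 and the bond from the arm CH2 to the carboxyl carbon. Tertiary homoallylic hydroperoxide A3, CO and methanol would react under Pd(OCOCF3)2, 2,2'-(propane-2,2-diyl)bis[(4S)-4-tert-butyl-4,5-dihydro-1,3-oxazole] and p-benzoquinone to give dioxolane ester A4.
- Merits: the ring, C3 and the arm at its final oxidation level in one step. This is better redox economy than the chosen plan, which spends three steps on acetylation, methanolysis and oxidation.
- Weak points: hydroperoxides oxidise zerovalent palladium and are reduced by palladium hydrides, and peroxypalladation is without precedent. The new centre is a quaternary carbon from a 1,1-disubstituted alkene, where ligand control is weakest. The enantiopure tertiary hydroperoxide A3 still has to be made by the same kind of invertive ring opening, so nothing is saved before the key step. The β-peroxy ester A4 must then pass through the basic olefination.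
- Comparison: the chosen plan sets against the better redox economy a metal-free ring closure with closer precedent and a base-stable arm.

Alternative 3: Cut C3–C4 and C5–O1. Silyl peroxyketal A5 would be ionised by SnCl4 and the peroxycarbenium ion trapped by alkene A6 in a formal [3+2] annulation to give dioxolane A7.
- Merits: the most convergent road; two simple fragments; a known annulation type; clearly fewer steps than the chosen plan.
- Weak points: both ring stereocentres are created at once from an achiral cation with only the remote C7 centre present. No absolute control and at best modest cis/trans control can be expected, so a mixture of four stereoisomers would have to be separated. The tertiary cation can also be lost to chloride capture or elimination.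
- Comparison: the chosen plan gives up convergence and pays more steps so that C3 comes from a building block and C5 from a catalyst.

Key step: step 10

Assumption: the sense of induction of the imidodiphosphorimidate acid with a hydroperoxide nucleophile cannot be predicted, so the enantiomer that favours the (5R) ring carbon in a first screen is to be used.

Assumption: (S)-2-methylglycidol 10 and oxazolidinone 1 are taken as purchasable in high enantiomeric purity (10 is otherwise available by Sharpless epoxidation of 2-methylprop-2-en-1-ol).

## Route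

Step 1
Reactants: 1 (4R)-4-benzyl-3-propanoyl-1,3-oxazolidin-2-one; 2 2,3-dibromoprop-1-ene
Product: 4 (4R)-4-benzyl-3-[(2S)-4-bromo-2-methylpent-4-enoyl]-1,3-oxazolidin-2-one, via sodium Z-enolate 3 (not isolated)
Conditions: NaN(SiMe3)2, THF, −78 °C; then 2, −78 to −40 °C
Reagents that add atoms: none
Why: Evans asymmetric alkylation; the chelated Z-enolate is attacked by the allylic bromide on the face opposite the benzyl group, which sets C7 (2S in 4, hence the (R)-auxiliary); only the allylic C–Br bond of 2 reacts, the alkenyl bromide is inert.

Step 2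
Reactants: 4 (4R)-4-benzyl-3-[(2S)-4-bromo-2-methylpent-4-enoyl]-1,3-oxazolidin-2-one
Product: 5 (2S)-4-bromo-2-methylpent-4-en-1-ol
Conditions: LiBH4, MeOH (1 equiv), Et2O, 0 °C
Reagents that add atoms: none
Why: Reductive cleavage of the N-acyl oxazolidinone to the primary alcohol; the α-stereocentre and the alkenyl bromide are not affected and the auxiliary is recovered.

Step 3
Reactants: 5 (2S)-4-bromo-2-methylpent-4-en-1-ol
Product: 6 (2S)-4-bromo-2-methylpent-4-en-1-yl 4-methylbenzenesulfonate
Conditions: TsCl, pyridine, CH2Cl2, 0 to 20 °C
Reagents that add atoms: 4-methylbenzenesulfonyl chloride, Cc1ccc(cc1)S(Cl)(=O)=O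
Why: Standard sulfonylation of a primary alcohol to provide the leaving group for the coupling.

Step 4
Reactants: 6 (2S)-4-bromo-2-methylpent-4-en-1-yl 4-methylbenzenesulfonate; 7 5-bromopent-1-ene
Product: 9 (4R)-2-bromo-4-methyldeca-1,9-diene, via pent-4-en-1-ylmagnesium bromide 8 (not isolated)
Conditions: 7, Mg, THF, 40 °C; then 6, Li2CuCl4 (5 mol %), THF, −20 to 0 °C
Reagents that add atoms: none
Why: Copper-catalysed sp3–sp3 coupling of a primary tosylate with a primary Grignard reagent (Kochi-type) forms C8–C9; alkenyl bromides are poor partners under these conditions, so the C5 bromide should survive; the stereocentre is not involved (S becomes R by the priority rules only).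

Step 5
Reactants: 10 [(2S)-2-methyloxiran-2-yl]methanol
Product: 11 [(2R)-2-methyloxiran-2-yl]methyl 4-methylbenzenesulfonate
Conditions: TsCl, Et3N, 4-(dimethylamino)pyridine (cat.), CH2Cl2, 0 °C
Reagents that add atoms: 4-methylbenzenesulfonyl chloride, Cc1ccc(cc1)S(Cl)(=O)=O
Why: Sulfonylation of the primary alcohol; no bond to the quaternary carbon is touched (S becomes R only because the sulfonate arm now outranks the ring carbon).

Step 6
Reactants: 9 (4R)-2-bromo-4-methyldeca-1,9-diene; 11 [(2R)-2-methyloxiran-2-yl]methyl 4-methylbenzenesulfonate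
Product: 14 (2R)-2-methyl-2-[(4R)-4-methyl-2-methylidenedec-9-en-1-yl]oxirane, via alkenylmagnesium bromide 12 (not isolated), via hydroxy tosylate 13 (not isolated)
Conditions: 9, Mg, THF, 45 °C; then CuI (10 mol %), 11 (1.2 equiv), THF, −40 to −15 °C, aq NH4Cl; then K2CO3, MeOH, 20 °C
Reagents that add atoms: none
Why: Copper-catalysed opening of the 2,2-disubstituted epoxide by the alkenyl Grignard reagent at the unsubstituted ring carbon forms C4–C5 without touching the C3–O bond; base then closes the transposed epoxide by intramolecular Williamson displacement of the tosylate, the classical glycidyl sulfonate sequence.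

Step 7
Reactants: 14 (2R)-2-methyl-2-[(4R)-4-methyl-2-methylidenedec-9-en-1-yl]oxirane
Product: 15 (2R)-2-methyl-2-[(4R)-4-methyl-2-methylidenedec-9-en-1-yl]oxetane
Conditions: (CH3)3S(O)I, KOC(CH3)3, tert-butanol, 50 °C
Reagents that add atoms: trimethylsulfoxonium iodide, C[S+](C)(C)=O.[I-]
Why: Epoxide-to-oxetane ring expansion with dimethylsulfoxonium methylide (Corey–Chaykovsky reagent); the ylide opens the epoxide at its CH2 and the tertiary alkoxide displaces dimethyl sulfoxide (4-exo-tet), a known route to 2,2-disubstituted oxetanes; the C3–O bond is never broken, so configuration is retained.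

Step 8
Reactants: 15 (2R)-2-methyl-2-[(4R)-4-methyl-2-methylidenedec-9-en-1-yl]oxetane
Product: 16 (3S,7R)-3-hydroperoxy-3,7-dimethyl-5-methylidenetridec-12-en-1-ol
Conditions: H2O2 (anhydrous, in Et2O, excess), Me3SiOSO2CF3 (0.2 equiv), Et2O, −78 to −40 °C; then Et3N
Reagents that add atoms: hydrogen peroxide, OO
Why: Lewis acid-promoted perhydrolysis of a 2,2-disubstituted oxetane; H2O2 attacks the activated tertiary carbon from the side opposite the ring oxygen (strain release, tight SN2-like transition state), so C3 is set with inversion and the two-carbon arm is released as the primary alcohol; this is a known route to 3-hydroperoxy alkan-1-ols.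

Step 9
Reactants: 16 (3S,7R)-3-hydroperoxy-3,7-dimethyl-5-methylidenetridec-12-en-1-ol
Product: 17 (3S,7R)-3-hydroperoxy-3,7-dimethyl-5-methylidenetridec-12-en-1-yl acetate
Conditions: immobilised Candida antarctica lipase B, vinyl acetate, tert-butyl methyl ether, 25 °C
Reagents that add atoms: vinyl acetate, C=COC(C)=O
Why: Lipase-catalysed transesterification with an enol ester; the acyl-enzyme should be trapped by the unhindered primary alcohol, while the hydroperoxide on a fully substituted carbon is a poor fit; the neutral medium avoids base-induced peroxide chemistry and acid-induced ring closure.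

Step 10
Reactants: 17 (3S,7R)-3-hydroperoxy-3,7-dimethyl-5-methylidenetridec-12-en-1-yl acetate
Product: 18 2-[(3R,5R)-3,5-dimethyl-5-[(2R)-2-methyloct-7-en-1-yl]-1,2-dioxolan-3-yl]ethyl acetate
Conditions: HN[P(NSO2CF3)(O2C20H10Ar2)]2 with Ar = 3,5-(CF3)2C6H3 (5 mol %, whichever enantiomer leads to the 5R dioxolane), cyclohexane, 4 Å molecular sieves, 20 °C
Reagents that add atoms: none
Why: Proposed new method: the confined acid is expected to transfer its proton to the terminal carbon of the 1,1-disubstituted alkene of 17 (Markovnikov sense) while the terminal hydroperoxide oxygen bonds to the developing tertiary C5 cation inside the chiral anion pocket, an asynchronous addition of O–H across C=C in which the added proton becomes part of the C5 methyl group; the closest known reaction types are the imidodiphosphorimidate-catalysed asymmetric intramolecular hydroalkoxylation of 1,1-disubstituted alkenols to tertiary cyclic ethers and the acid- or Hg(OAc)2-mediated cyclisation of unsaturated hydroperoxides, neither of which combines a hydroperoxide nucleophile with a chiral acid. The 1,2-dioxolane closes in the 5-exo-trig mode (O1 onto C5, the former methylidene carbon left outside the ring). The new stereocentre C5 has to be set by the catalyst, since C3 lies across a flexible methylene with two substituents of similar size and C7 is acyclic and remote, so the counteranion must select the alkene face and both antipodes of the acid are to be tried for the matched case. C3 and C7 are not touched. The step needs chemoselective protonation of the methylidene in preference to the monosubstituted chain-end alkene, which the tertiary against secondary cation stability secures. It needs the hydroperoxide to be the only oxygen nucleophile, which the acetate on the arm secures, and it needs the tertiary hydroperoxide to resist acid-induced O–O heterolysis, which is helped by the absence of aryl or other good migrating groups on C3.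

Step 11
Reactants: 18 2-[(3R,5R)-3,5-dimethyl-5-[(2R)-2-methyloct-7-en-1-yl]-1,2-dioxolan-3-yl]ethyl acetate
Product: 19 2-[(3R,5R)-3,5-dimethyl-5-[(2R)-2-methyl-7-oxoheptyl]-1,2-dioxolan-3-yl]ethyl acetate
Conditions: O3, CH2Cl2, −78 °C; then Me2S, −78 to 20 °C
Reagents that add atoms: ozone, [O-][O+]=O
Why: Ozonolysis with reductive work-up cleaves the only alkene left in the molecule to the C12 aldehyde; a dialkyl peroxide with fully substituted α-carbons and the acetate are inert to ozone and to dimethyl sulfide.

Step 12
Reactants: 20 tert-butyl acetate; 21 [(1E)-3-bromoprop-1-en-1-yl]benzene (cinnamyl bromide)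
Product: 23 tert-butyl (4E)-5-phenylpent-4-enoate, via lithium ester enolate 22 (not isolated)
Conditions: LiN(iPr)2, THF, −78 °C; then 21, −78 to 0 °C
Reagents that add atoms: none
Why: SN2 alkylation of a lithium ester enolate with a primary allylic bromide forms C14–C15 and keeps the E styrenyl geometry.

Step 13
Reactants: 23 tert-butyl (4E)-5-phenylpent-4-enoate
Product: 24 (4E)-5-phenylpent-4-en-1-ol
Conditions: LiAlH4, Et2O, 0 °C
Reagents that add atoms: none
Why: Hydride reduction of the ester to the primary alcohol; the non-conjugated styrenyl alkene is not reduced.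

Step 14
Reactants: 24 (4E)-5-phenylpent-4-en-1-ol
Product: 25 1-phenyl-5-{[(4E)-5-phenylpent-4-en-1-yl]sulfanyl}-1H-tetrazole
Conditions: PPh3, diisopropyl azodicarboxylate, 1-phenyl-1H-tetrazole-5-thiol, THF, 0 to 20 °C
Reagents that add atoms: 1-phenyl-1H-tetrazole-5-thiol, Sc1nnnn1-c1ccccc1
Why: Mitsunobu thioetherification of a primary alcohol with the acidic heteroaryl thiol.

Step 15
Reactants: 25 1-phenyl-5-{[(4E)-5-phenylpent-4-en-1-yl]sulfanyl}-1H-tetrazole
Product: 26 1-phenyl-5-{[(4E)-5-phenylpent-4-en-1-yl]sulfonyl}-1H-tetrazole
Conditions: (NH4)6Mo7O24·4H2O (10 mol %), 30% aq H2O2, EtOH, 0 to 20 °C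
Reagents that add atoms: hydrogen peroxide, OO
Why: Molybdate-catalysed oxidation of the sulfide to the sulfone, the usual preparation of Julia–Kocienski reagents in the presence of alkenes.

Step 16
Reactants: 19 2-[(3R,5R)-3,5-dimethyl-5-[(2R)-2-methyl-7-oxoheptyl]-1,2-dioxolan-3-yl]ethyl acetate; 26 1-phenyl-5-{[(4E)-5-phenylpent-4-en-1-yl]sulfonyl}-1H-tetrazole
Product: 28 2-[(3R,5R)-3,5-dimethyl-5-[(2R,7E,11E)-2-methyl-12-phenyldodeca-7,11-dien-1-yl]-1,2-dioxolan-3-yl]ethyl acetate, via potassium sulfonyl carbanion 27 (not isolated)
Conditions: 26, KN(SiMe3)2, 1,2-dimethoxyethane, −60 °C; then 19, −60 to 20 °C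
Reagents that add atoms: none
Why: Julia–Kocienski olefination; addition, Smiles rearrangement and anti-elimination should give the E C12=C13 alkene from unbranched partners; the ring carbons carry no α-hydrogen and the arm is still at the alcohol level, so neither peroxide fragmentation nor β-elimination is open to the base.

Step 17
Reactants: 28 2-[(3R,5R)-3,5-dimethyl-5-[(2R,7E,11E)-2-methyl-12-phenyldodeca-7,11-dien-1-yl]-1,2-dioxolan-3-yl]ethyl acetate
Product: 29 2-[(3R,5R)-3,5-dimethyl-5-[(2R,7E,11E)-2-methyl-12-phenyldodeca-7,11-dien-1-yl]-1,2-dioxolan-3-yl]ethan-1-ol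
Conditions: K2CO3 (0.3 equiv), MeOH, 0 to 20 °C
Reagents that add atoms: none
Why: Base-catalysed transesterification of the acetate with methanol; the fully substituted dialkyl peroxide is stable to carbonate in methanol.

Step 18
Reactants: 29 2-[(3R,5R)-3,5-dimethyl-5-[(2R,7E,11E)-2-methyl-12-phenyldodeca-7,11-dien-1-yl]-1,2-dioxolan-3-yl]ethan-1-ol
Product: 31 2-[(3S,5R)-3,5-dimethyl-5-[(2R,7E,11E)-2-methyl-12-phenyldodeca-7,11-dien-1-yl]-1,2-dioxolan-3-yl]acetic acid, via dioxolanylacetaldehyde 30 (not isolated)
Conditions: 2,2,6,6-tetramethylpiperidin-1-oxyl (20 mol %), PhI(OAc)2 (2.5 equiv), MeCN/aq pH 7 phosphate buffer, 20 °C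
Reagents that add atoms: water, O
Why: Oxoammonium-catalysed oxidation of the primary alcohol through aldehyde 30 and its hydrate to the acid under near-neutral conditions that should spare both alkenes and the peroxide; no stereocentre is touched (3R becomes 3S by the priority rules only).

## Compound list

1 | (4R)-4-benzyl-3-propanoyl-1,3-oxazolidin-2-one | CCC(=O)N1[C@H](Cc2ccccc2)COC1=O | starting material
2 | 2,3-dibromoprop-1-ene | C=C(Br)CBr | starting material
3 | sodium (Z)-enolate of 1 (not isolated) | C/C=C(\[O-])N1[C@H](Cc2ccccc2)COC1=O.[Na+] | intermediate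
4 | (4R)-4-benzyl-3-[(2S)-4-bromo-2-methylpent-4-enoyl]-1,3-oxazolidin-2-one | C[C@@H](CC(Br)=C)C(=O)N1[C@H](Cc2ccccc2)COC1=O | intermediate
5 | (2S)-4-bromo-2-methylpent-4-en-1-ol | C[C@H](CO)CC(Br)=C | intermediate
6 | (2S)-4-bromo-2-methylpent-4-en-1-yl 4-methylbenzenesulfonate | C[C@H](COS(=O)(=O)c1ccc(C)cc1)CC(Br)=C | intermediate
7 | 5-bromopent-1-ene | C=CCCCBr | starting material
8 | pent-4-en-1-ylmagnesium bromide (not isolated) | C=CCCC[Mg]Br | intermediate
9 | (4R)-2-bromo-4-methyldeca-1,9-diene | C[C@H](CCCCC=C)CC(Br)=C | intermediate
10 | [(2S)-2-methyloxiran-2-yl]methanol ((S)-2-methylglycidol) | C[C@]1(CO)CO1 | starting material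
11 | [(2R)-2-methyloxiran-2-yl]methyl 4-methylbenzenesulfonate | C[C@]1(COS(=O)(=O)c2ccc(C)cc2)CO1 | intermediate
12 | [(4R)-4-methyldeca-1,9-dien-2-yl]magnesium bromide (not isolated) | C[C@H](CCCCC=C)CC(=C)[Mg]Br | intermediate
13 | (2R,6R)-2-hydroxy-2,6-dimethyl-4-methylidenedodec-11-en-1-yl 4-methylbenzenesulfonate (not isolated) | C[C@H](CCCCC=C)CC(=C)C[C@](O)(C)COS(=O)(=O)c1ccc(C)cc1 | intermediate
14 | (2R)-2-methyl-2-[(4R)-4-methyl-2-methylidenedec-9-en-1-yl]oxirane | C[C@H](CCCCC=C)CC(=C)C[C@]1(C)CO1 | intermediate
15 | (2R)-2-methyl-2-[(4R)-4-methyl-2-methylidenedec-9-en-1-yl]oxetane | C[C@H](CCCCC=C)CC(=C)C[C@]1(C)CCO1 | intermediate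
16 | (3S,7R)-3-hydroperoxy-3,7-dimethyl-5-methylidenetridec-12-en-1-ol | C[C@H](CCCCC=C)CC(=C)C[C@@](C)(CCO)OO | intermediate
17 | (3S,7R)-3-hydroperoxy-3,7-dimethyl-5-methylidenetridec-12-en-1-yl acetate | C[C@H](CCCCC=C)CC(=C)C[C@@](C)(CCOC(C)=O)OO | intermediate
18 | 2-[(3R,5R)-3,5-dimethyl-5-[(2R)-2-methyloct-7-en-1-yl]-1,2-dioxolan-3-yl]ethyl acetate | C[C@H](CCCCC=C)C[C@]1(C)C[C@@](C)(CCOC(C)=O)OO1 | intermediate
19 | 2-[(3R,5R)-3,5-dimethyl-5-[(2R)-2-methyl-7-oxoheptyl]-1,2-dioxolan-3-yl]ethyl acetate | C[C@H](CCCCC=O)C[C@]1(C)C[C@@](C)(CCOC(C)=O)OO1 | intermediate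
20 | tert-butyl acetate | CC(=O)OC(C)(C)C | starting material
21 | [(1E)-3-bromoprop-1-en-1-yl]benzene (cinnamyl bromide) | BrC/C=C/c1ccccc1 | starting material
22 | lithium enolate of tert-butyl acetate (not isolated) | C=C([O-])OC(C)(C)C.[Li+] | intermediate
23 | tert-butyl (4E)-5-phenylpent-4-enoate | CC(C)(C)OC(=O)CC/C=C/c1ccccc1 | intermediate
24 | (4E)-5-phenylpent-4-en-1-ol | OCCC/C=C/c1ccccc1 | intermediate
25 | 1-phenyl-5-{[(4E)-5-phenylpent-4-en-1-yl]sulfanyl}-1H-tetrazole | C(CC/C=C/c1ccccc1)Sc1nnnn1-c1ccccc1 | intermediate
26 | 1-phenyl-5-{[(4E)-5-phenylpent-4-en-1-yl]sulfonyl}-1H-tetrazole | O=S(=O)(CCC/C=C/c1ccccc1)c1nnnn1-c1ccccc1 | intermediate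
27 | potassium salt of the α-sulfonyl carbanion of 26 (not isolated) | [K+].O=S(=O)([CH-]CC/C=C/c1ccccc1)c1nnnn1-c1ccccc1 | intermediate
28 | 2-[(3R,5R)-3,5-dimethyl-5-[(2R,7E,11E)-2-methyl-12-phenyldodeca-7,11-dien-1-yl]-1,2-dioxolan-3-yl]ethyl acetate | C[C@H](CCCC/C=C/CC/C=C/c1ccccc1)C[C@]1(C)C[C@@](C)(CCOC(C)=O)OO1 | intermediate
29 | 2-[(3R,5R)-3,5-dimethyl-5-[(2R,7E,11E)-2-methyl-12-phenyldodeca-7,11-dien-1-yl]-1,2-dioxolan-3-yl]ethan-1-ol | C[C@H](CCCC/C=C/CC/C=C/c1ccccc1)C[C@]1(C)C[C@@](C)(CCO)OO1 | intermediate
30 | 2-[(3S,5R)-3,5-dimethyl-5-[(2R,7E,11E)-2-methyl-12-phenyldodeca-7,11-dien-1-yl]-1,2-dioxolan-3-yl]acetaldehyde (not isolated) | C[C@H](CCCC/C=C/CC/C=C/c1ccccc1)C[C@]1(C)C[C@@](C)(CC=O)OO1 | intermediate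
31 | 2-[(3S,5R)-3,5-dimethyl-5-[(2R,7E,11E)-2-methyl-12-phenyldodeca-7,11-dien-1-yl]-1,2-dioxolan-3-yl]acetic acid | C[C@H](CCCC/C=C/CC/C=C/c1ccccc1)C[C@]1(C)C[C@@](C)(CC(=O)O)OO1 | target

## Step count and least certain steps

Total step count: 18. Longest linear sequence: 13 steps (steps 1–4, 6–11 and 16–18).

**Step 10 (key step).** Most likely failure: poor facial selectivity at C5, because a hydroperoxide places its nucleophilic oxygen one atom further from the stereo-defining backbone than an alcohol does and may sit loosely in the anion pocket. Second: acid-induced decomposition of the tertiary hydroperoxide (O–O heterolysis with alkyl migration) or isomerisation of the methylidene before ring closure.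

Fallback with known chemistry, from 17 back to 18: cycloperoxymercuration of 17 with Hg(OAc)2 (1.0 equiv) in CH2Cl2 closes the same C5–O1 bond 5-exo and gives the organomercurial 2-[(3R)-5-[(acetoxymercurio)methyl]-3-methyl-5-[(2R)-2-methyloct-7-en-1-yl]-1,2-dioxolan-3-yl]ethyl acetate F1 as a C5 epimer pair. Reductive demercuration with NaBH4 in cold aqueous NaOH then gives 18 together with its epimer 2-[(3R,5S)-3,5-dimethyl-5-[(2R)-2-methyloct-7-en-1-yl]-1,2-dioxolan-3-yl]ethyl acetate F2, from which 18 is separated by chromatography. Catalyst control is given up and half of the material at best is used.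

**Step 8.** Most likely failure: erosion of configuration at C3 through ionisation of the activated oxetane, possibly assisted by the neighbouring methylidene π-bond. Second: premature, uncontrolled closure of the new hydroperoxide onto the C5 alkene under the strong acid.

Fallback, from 15 back to 18, with the order of the two C–O bond formations reversed:
- Mukaiyama–Isayama peroxidation of 15 (Co(acac)2, O2, Et3SiH, 1,2-dichloroethane) at the methylidene, which reacts faster than the monosubstituted chain-end alkene, gives (2S)-2-[(4R)-2,4-dimethyl-2-[(triethylsilyl)peroxy]dec-9-en-1-yl]-2-methyloxetane F3 as an epimer pair at the new carbon.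
- Desilylation with n-Bu4NF buffered with acetic acid gives (2S)-2-[(4R)-2-hydroperoxy-2,4-dimethyldec-9-en-1-yl]-2-methyloxetane F4.
- Yb(OSO2CF3)3 then promotes the known intramolecular 5-exo opening of the oxetane by the hydroperoxide, with inversion at the oxetane carbon enforced by the tether. This gives 2-[(3R,5R)-3,5-dimethyl-5-[(2R)-2-methyloct-7-en-1-yl]-1,2-dioxolan-3-yl]ethan-1-ol F5 and its epimer 2-[(3R,5S)-3,5-dimethyl-5-[(2R)-2-methyloct-7-en-1-yl]-1,2-dioxolan-3-yl]ethan-1-ol F6, which are separated.
- Acetylation of F5 (Ac2O, pyridine) gives 18.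

This detour secures C3 but gives up control at C5.

**Step 9.** Most likely failure: competing acylation of the hydroperoxide to a perester, or slow turnover if the peroxide damages the enzyme.

Fallback, from 16 back to 17, protecting the more acidic O–H first: t-BuMe2SiCl with Et3N in CH2Cl2 and no nucleophilic catalyst should silylate the hydroperoxide (far more acidic than the alcohol) to give (3S,7R)-3-[(tert-butyldimethylsilyl)peroxy]-3,7-dimethyl-5-methylidenetridec-12-en-1-ol F7. Ordinary acetylation (Ac2O, pyridine) gives (3S,7R)-3-[(tert-butyldimethylsilyl)peroxy]-3,7-dimethyl-5-methylidenetridec-12-en-1-yl acetate F8. Buffered fluoride (HF·pyridine) then cleaves the labile silyl peroxide to 17.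

**Step 6.** Most likely failure: attack of the organomagnesium reagent or of bromide at the sulfonate-bearing carbon, or early re-closure of the alkoxide to the new epoxide followed by a second addition.

Fallback, from 10 and 12 back to 13, with no leaving group present during C–C bond formation: free glycidol 10 is deprotonated with CH3MgCl (1 equiv, THF, −40 °C) and opened by 12 with CuI to give (2R,6R)-2,6-dimethyl-4-methylidenedodec-11-ene-1,2-diol F9. Selective tosylation of its primary hydroxyl (TsCl, pyridine) gives 13, which is closed to 14 with K2CO3 in methanol as in step 6.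

## Further compounds

F1 | step 10 | 2-[(3R)-5-[(acetoxymercurio)methyl]-3-methyl-5-[(2R)-2-methyloct-7-en-1-yl]-1,2-dioxolan-3-yl]ethyl acetate (C5 epimer pair) | CC(=O)O[Hg]CC1(C[C@H](C)CCCCC=C)C[C@@](C)(CCOC(C)=O)OO1
F2 | step 10 | 2-[(3R,5S)-3,5-dimethyl-5-[(2R)-2-methyloct-7-en-1-yl]-1,2-dioxolan-3-yl]ethyl acetate | C[C@H](CCCCC=C)C[C@@]1(C)C[C@@](C)(CCOC(C)=O)OO1
F3 | step 8 | (2S)-2-[(4R)-2,4-dimethyl-2-[(triethylsilyl)peroxy]dec-9-en-1-yl]-2-methyloxetane (epimer pair at the peroxy carbon) | CC[Si](CC)(CC)OOC(C)(C[C@H](C)CCCCC=C)C[C@]1(C)CCO1
F4 | step 8 | (2S)-2-[(4R)-2-hydroperoxy-2,4-dimethyldec-9-en-1-yl]-2-methyloxetane (epimer pair at the peroxy carbon) | OOC(C)(C[C@H](C)CCCCC=C)C[C@]1(C)CCO1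
F5 | step 8 | 2-[(3R,5R)-3,5-dimethyl-5-[(2R)-2-methyloct-7-en-1-yl]-1,2-dioxolan-3-yl]ethan-1-ol | C[C@H](CCCCC=C)C[C@]1(C)C[C@@](C)(CCO)OO1
F6 | step 8 | 2-[(3R,5S)-3,5-dimethyl-5-[(2R)-2-methyloct-7-en-1-yl]-1,2-dioxolan-3-yl]ethan-1-ol | C[C@H](CCCCC=C)C[C@@]1(C)C[C@@](C)(CCO)OO1
F7 | step 9 | (3S,7R)-3-[(tert-butyldimethylsilyl)peroxy]-3,7-dimethyl-5-methylidenetridec-12-en-1-ol | C[C@H](CCCCC=C)CC(=C)C[C@@](C)(CCO)OO[Si](C)(C)C(C)(C)C
F8 | step 9 | (3S,7R)-3-[(tert-butyldimethylsilyl)peroxy]-3,7-dimethyl-5-methylidenetridec-12-en-1-yl acetate | C[C@H](CCCCC=C)CC(=C)C[C@@](C)(CCOC(C)=O)OO[Si](C)(C)C(C)(C)C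
F9 | step 6 | (2R,6R)-2,6-dimethyl-4-methylidenedodec-11-ene-1,2-diol | C[C@H](CCCCC=C)CC(=C)C[C@](O)(C)CO
A1 | alternative 1 | (6R,11E,15E)-4,6-dimethyl-16-phenylhexadeca-3,11,15-trien-2-one (3E/3Z mixture) | CC(=O)C=C(C)C[C@H](C)CCCC/C=C/CC/C=C/c1ccccc1
A2 | alternative 1 | (5R)-3,5-dimethyl-5-[(2R,7E,11E)-2-methyl-12-phenyldodeca-7,11-dien-1-yl]-1,2-dioxolan-3-ol (C3 epimers) | C[C@H](CCCC/C=C/CC/C=C/c1ccccc1)C[C@]1(C)CC(C)(O)OO1
A3 | alternative 2 | tert-butyl{[(6R,8R)-8-hydroperoxy-6,8,10-trimethylundec-10-en-1-yl]oxy}dimethylsilane | C[C@H](CCCCCO[Si](C)(C)C(C)(C)C)C[C@](OO)(C)CC(C)=C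
A4 | alternative 2 | methyl 2-[(3S,5R)-5-[(2R)-7-(tert-butyldimethylsilyloxy)-2-methylheptyl]-3,5-dimethyl-1,2-dioxolan-3-yl]acetate | C[C@H](CCCCCO[Si](C)(C)C(C)(C)C)C[C@]1(C)C[C@@](C)(CC(=O)OC)OO1
A5 | alternative 3 | triethyl{[2-methoxy-4-(triisopropylsilyloxy)butan-2-yl]peroxy}silane | COC(C)(CCO[Si](C(C)C)(C(C)C)C(C)C)OO[Si](CC)(CC)CC
A6 | alternative 3 | methyl (6R)-6,8-dimethylnon-8-enoate | C=C(C)C[C@H](C)CCCCC(=O)OC
A7 | alternative 3 | methyl (6R)-7-[(3R,5R)-3,5-dimethyl-3-[2-(triisopropylsilyloxy)ethyl]-1,2-dioxolan-5-yl]-6-methylheptanoate | C[C@H](CCCCC(=O)OC)C[C@]1(C)C[C@@](C)(CCO[Si](C(C)C)(C(C)C)C(C)C)OO1
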